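## Structural features

The target is an isocoumarin (1H-isochromen-1-one): benzene ring A is fused through C4a–C8a to a pyranone made of the C1 lactone carbonyl, O2 and the C3=C4 enol double bond, with a pentyl chain on C3. Ring A carries a free hydroxyl on C6 and, on C8 (peri to the lactone carbonyl), an ether oxygen bound to C1' of ring B, a 2-hydroxy-4-methoxy-6-pentylphenyl group. The molecule has no stereocentre, so no relative or absolute configuration has to be controlled. The fragile groups are:
- the enol lactone, which hydroxide or alkoxide opens and whose C3=C4 bond can be saturated by hydrogen on a metal;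
- the 1,2,4-trioxygenated ring B, which is easily oxidised and easily attacked by electrophiles at C3' and C5';
- any benzylic C1–O derivative of ring A before oxidation, because it lies ortho and para to oxygen donors and ionises readily.

Three phenolic oxygens must end up differentiated (C6–OH, C2'–OH, C4'–OMe) beside the diaryl ether. The real difficulty is the C8–O–C1' ether: C1' has two ortho substituents on an electron-rich ring and C8 lies next to C8a with its carbonyl carbon, so a late union of two arenes is unattractive. The key step uses the fact that ring A is a resorcinol monoether with oxygen on C6 and C8 (meta), hydrogen on C5 and C7, and carbon substituents on the neighbouring C8a and C4a. That pattern is the four-carbon unit C6–C8a–C4a–C5 of a vinylketene joined to the two-carbon unit C7–C8 of an oxygen-substituted alkyne that already carries ring B.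

## Logic of the disconnections

33 to 32. No skeletal bond is cut; the O–H bonds at C6 and C2' become O–benzyl bonds. Both phenols must be masked during the oxidations, and one kind of group allows a single unmasking. The demand is a cleavage that spares C3=C4, the lactone, the C4' methyl ether and the diaryl ether, which points to a Lewis acid with a cation scavenger and away from hydrogen on a metal.

32 to 31. The O2–C3 bond of the enol lactone is cut. The heterocycle becomes an open chain with a carboxyl group at C1 and a ketone at C3. The forward step is an acid-mediated cyclodehydration, with no base.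

31 to 29 to 28. The C1 carboxyl and the C3 ketone are taken back to alcohols and then to silyl ethers. The ring-forming step runs through ketenes at high temperature, where carbonyl groups at C1 and C3 would interfere and silyl ethers are inert. The price is two oxidations, and the forward oxidation must convert both hydroxyls without letting a hydroxy aldehyde close to a lactol.

28 to 27. The C6 O–benzyl bond is cut. The phenol that the ring-forming step sets free has to be capped before any oxidant is used.

27 to 22 plus 13. Three bonds of ring A are cut: C6–C7, C8–C8a and C5–C6. Ring A disappears. 22 is a four-membered enone holding C6, C8a, C4a and C5 with both side chains, and 13 holds C7, C8, the ether oxygen and all of ring B. The crowded ether is no longer an arene–arene coupling. The connectivity of 22, 13 and 27 was re-derived from the mechanism and is consistent: the carbonyl carbon of 22 becomes C6, its substituted alkene carbons become C8a and C4a, and its CH2 becomes C5. The forward step needs one regiochemistry in the ketene–alkyne union.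

13 to 10 to 7 plus 8. The bond between the ring-B oxygen and C8 is cut and the alkyne is traced to a dichlorovinyl ether. The hindered phenoxide of 7 only has to add to a small linear two-carbon electrophile (9, made from 8), which is sterically easy. The forward sequence needs a clean double dehalogenation.

7 to 5 to 4 to 3 to 1. The C1'–O bond is traced to a C1'–CHO bond (aryl migration to oxygen), and then the O–benzyl, O–methyl and C–formyl bonds are cut. 1 already has the pentyl group and the two meta oxygens. The formyl group marks the position for the third oxygen and, through its hydrogen bond, tells the two hydroxyls apart. The demands are formylation next to the pentyl group and methylation of the non-chelated hydroxyl only.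

22 to 21 to 18 plus 19. The two C–Cl bonds are cut first, then the ring bonds C6–C8a and C4a–C5 (target numbering) made by cycloaddition of 20 to the alkyne. The forward step must bond the chain-bearing alkyne carbon to the CCl2 carbon.

18 to 17 to 14 plus 15. The O–Si bond at the C3 oxygen is cut, then the C4a–C4 bond made by opening an epoxide with an acetylide. This gives two purchasable pieces, and the C3 oxygen comes from the epoxide. The attack must occur at the unsubstituted epoxide carbon.

## Other disconnections considered

Alternative 1: The cut is at C4a–C4 and C8a–C1, with ring A kept as an aryne that already carries the diaryl ether.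
- Forward key step: fluoride unmasks the 3-aryloxy aryne from silyl triflate A1. The anion of dimethyl malonate A2 adds at C4a, the aryne carbon remote from the aryloxy group. The aryl anion at C8a closes onto an ester carbonyl and the four-membered alkoxide fragments to homophthalate A3.
- In favour: both carbon substituents of ring A arrive in one operation, and the regiochemistry follows the inductive effect of the aryloxy group. C1 arrives at the carboxyl oxidation level, which is better than the chosen plan, where C1 is raised by two oxidations.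
- Against: A1 already contains the C8–O–C1' bond, so the hindered ether must first be made by joining two arenes, the bond the chosen plan assembles from small pieces. An ortho-silyl triflate on a trioxygenated ring also costs several steps. After the insertion C3 and the pentyl chain are still missing, so a hexanoyl unit must be attached at C4, one ester carbon discarded and the lactone closed.
- Comparison: on convergence the two plans are equal. On mechanism a polar addition stands against a pericyclic cascade, both steered by an oxygen substituent. On step economy Alternative 1 is about equal after its key step and longer before it. The chosen plan is preferred because it avoids the arene–arene etherification.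

Alternative 2: The cut is at C4a–C8a and O2–C1, with the whole bicycle folded from a masked polyketide chain.
- Forward key step: an amine base induces aldol condensation of the dioxinone carbon (future C8a) of A4 onto the C4a ketone, which aromatises ring A. Acid in the same flask unmasks the C3 ketone, whose enol oxygen opens the benzodioxinone at C1 to give A5.
- In favour: both rings close in one flask, ring A needs no protecting group, and C1 and C3 have the right oxidation level from the start. For the isocoumarin core this is clearly better than the chosen plan, which spends five steps after ring formation.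
- Against: A5 has two free phenols, and the C8 hydroxyl is hydrogen-bonded to the lactone carbonyl and is the less nucleophilic one. The ring-B partner is electron-rich with both ortho positions occupied, so it has no activation for nucleophilic substitution and is a poor substrate for metal-mediated etherification. The enol lactone would also be exposed to the base of such a coupling.
- Comparison: Alternative 2 solves the easy part of 33 better and leaves the hard bond to the least suitable method. The chosen plan accepts the extra oxidation-level changes to make that bond by phenoxide addition to a two-carbon electrophile.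

Alternative 3: The cut is at C1'–C6' and C2'–C3' of ring B, which is built as a cyclohexane-1,3-dione on the ether oxygen and aromatised late.
- Forward key step: with an alkoxide base the aryloxymalonate A6 adds to enone A7 in a Michael reaction, and the methyl ketone then closes onto a malonate ester to give dione A8.
- In favour: the C8–O–C1' bond is never made by joining two arenes, because the oxygen is alkylated with a malonate. On this central point Alternative 3 is the equal of the chosen plan. The reagents are cheap and the ring-B pentyl group comes with A7.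
- Against: the Michael donor is a fully substituted, oxygen-bearing carbon and the acceptor is β-alkylated, so the addition builds a quaternary carbon next to a tertiary one and should be slow and reversible. Afterwards an ester must be removed, the ring dehydrogenated, and the two new ring-B oxygens differentiated (methyl on C4'–O, none on C2'–O). Ring A still holds only a methyl group and an ester that must be extended to the pentyl pyranone.
- Comparison: the strategic idea is the same, a ring built onto the oxygen. The chosen plan builds the simpler ring A in one regiodefined step with the three ring-B oxygens already differentiated, and Alternative 3 needs several selective steps after its key step. It is judged longer and less certain.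

Key step: step 11

Assumptions (remarks on the chemistry):
- 1, 8, 14, 15 and 19 are taken as purchased.
- The carbinol carbon that becomes C3 is racemic in every intermediate and is erased in step 14; 33 is achiral.
- In Alternative 2 the mask of the C3 ketone is taken to be a dioxolane.
- TBS stands for tert-butyldimethylsilyl.

## Route

Step 1
Reactants: 1 olivetol (5-pentylbenzene-1,3-diol)
Product: 3 2,4-dihydroxy-6-pentylbenzaldehyde, via aryl iminium chloride 2 (not isolated)
Conditions: POCl3, DMF, 0 °C → rt; then H2O, 50 °C
Reagents that add atoms: N,N-dimethylformamide, CN(C)C=O (formyl carbon); water, O (carbonyl oxygen)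
Why: Vilsmeier–Haack formylation of a resorcinol; the position para to one hydroxyl and ortho to the other is the most nucleophilic and less crowded than the position between the two oxygens, and the iminium salt 2 is hydrolysed on aqueous heating.

Step 2
Reactants: 3 2,4-dihydroxy-6-pentylbenzaldehyde
Product: 4 2-hydroxy-4-methoxy-6-pentylbenzaldehyde
Conditions: MeI (1.1 equiv), K2CO3 (1.1 equiv), acetone, rt
Reagents that add atoms: iodomethane, CI
Why: Williamson etherification; the C2 hydroxyl is hydrogen-bonded to the formyl group and less acidic, so one equivalent of base and electrophile should alkylate only the C4 hydroxyl.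

Step 3
Reactants: 4 2-hydroxy-4-methoxy-6-pentylbenzaldehyde
Product: 5 2-(benzyloxy)-4-methoxy-6-pentylbenzaldehyde
Conditions: BnBr, K2CO3, DMF, 60 °C
Reagents that add atoms: benzyl bromide, BrCc1ccccc1
Why: Williamson benzylation of the remaining chelated phenol, which needs a polar solvent and warming; the benzyl ether survives organolithium, heat, fluoride and oxidants later on.

Step 4
Reactants: 5 2-(benzyloxy)-4-methoxy-6-pentylbenzaldehyde
Product: 7 2-(benzyloxy)-4-methoxy-6-pentylphenol, via aryl formate 6 (not isolated)
Conditions: mCPBA, CH2Cl2, 0 °C → rt; then K2CO3 (cat.), MeOH, rt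
Reagents that add atoms: 3-chloroperbenzoic acid, OOC(=O)c1cccc(Cl)c1
Why: Baeyer–Villiger (Dakin-type) oxidation; the electron-rich aryl group with ortho and para oxygen donors migrates in preference to hydrogen, and methanolysis of formate 6 frees the phenol that carries the future ether oxygen.

Step 5
Reactants: 7 2-(benzyloxy)-4-methoxy-6-pentylphenol; 8 trichloroethylene
Product: 10 1-(benzyloxy)-2-{[(E)-1,2-dichloroethenyl]oxy}-5-methoxy-3-pentylbenzene, via dichloroacetylene 9 (not isolated)
Conditions: K2CO3, DMF, 70 °C
Reagents that add atoms: none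
Why: Base eliminates HCl from 8 to give 9, to which the phenoxide adds in anti fashion (the known route to aryl 1,2-dichlorovinyl ethers); the linear electrophile is small enough for a phenoxide with two ortho substituents.

Step 6
Reactants: 10 1-(benzyloxy)-2-{[(E)-1,2-dichloroethenyl]oxy}-5-methoxy-3-pentylbenzene
Product: 13 1-(benzyloxy)-2-(ethynyloxy)-5-methoxy-3-pentylbenzene, via chloroethynyl ether 11 (not isolated), via lithium aryloxyacetylide 12 (not isolated)
Conditions: n-BuLi (2.5 equiv), THF, −78 → −40 °C; then H2O, −78 °C
Reagents that add atoms: none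
Why: The established dichlorovinyl ether to ynol ether conversion: dehydrochlorination gives 11, chlorine–lithium exchange gives 12, and protonation gives the terminal alkynyl ether; the low temperature protects the benzyl ether and the ring from metalation.

Step 7
Reactants: 14 tert-butyldimethyl(prop-2-yn-1-yloxy)silane; 15 2-pentyloxirane (racemic)
Product: 17 1-[(TBS)oxy]dec-2-yn-5-ol (racemic), via lithium acetylide 16 (not isolated)
Conditions: n-BuLi, THF, −78 °C; BF3·OEt2; then 15, −78 °C; then H2O
Reagents that add atoms: none
Why: Yamaguchi–Hirao alkynylation; the BF3-activated epoxide is opened by 16 at its unsubstituted carbon, which sets the C4a–C4 bond and places the C3 oxygen in one step; the carbinol centre is racemic and is erased later.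

Step 8
Reactants: 17 1-[(TBS)oxy]dec-2-yn-5-ol
Product: 18 1,5-bis[(TBS)oxy]dec-2-yne (racemic)
Conditions: TBSCl, imidazole, DMF, rt
Reagents that add atoms: tert-butyldimethylsilyl chloride, CC(C)(C)[Si](C)(C)Cl
Why: Standard silylation of a secondary alcohol; a silyl ether is the least electron-withdrawing and least nucleophilic oxygen protecting group, which matters for the regiochemistry and chemoselectivity of step 9.

Step 9
Reactants: 18 1,5-bis[(TBS)oxy]dec-2-yne; 19 trichloroacetyl chloride
Product: 21 4,4-dichloro-2-{[(TBS)oxy]methyl}-3-{2-[(TBS)oxy]heptyl}cyclobut-2-en-1-one (racemic), via dichloroketene 20 (not isolated)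
Conditions: Zn–Cu couple, Et2O/DME, rt, slow addition of 19
Reagents that add atoms: none
Why: Dichloroketene–alkyne (2+2) cycloaddition; the ketene carbonyl carbon bonds to the alkyne carbon that is poorer at bearing positive charge, the one next to the propargylic C–O bond, so the chain-bearing carbon should join CCl2 and the silyloxymethyl group should end on C2. DME ties up ZnCl2, and the bulky silyl ethers do not undergo the ketene-induced rearrangement open to alkyl propargyl ethers.

Step 10
Reactants: 21 4,4-dichloro-2-{[(TBS)oxy]methyl}-3-{2-[(TBS)oxy]heptyl}cyclobut-2-en-1-one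
Product: 22 2-{[(TBS)oxy]methyl}-3-{2-[(TBS)oxy]heptyl}cyclobut-2-en-1-one (racemic)
Conditions: Zn dust, AcOH, TMEDA, EtOH, 0 °C → rt
Reagents that add atoms: none
Why: Reductive removal of both α-chlorines by zinc under amine-buffered conditions, the standard second stage of the dichloroketene route to cyclobutenones; the buffer keeps the silyl ethers and the strained enone intact.

Step 11
Reactants: 22 2-{[(TBS)oxy]methyl}-3-{2-[(TBS)oxy]heptyl}cyclobut-2-en-1-one; 13 1-(benzyloxy)-2-(ethynyloxy)-5-methoxy-3-pentylbenzene
Product: 27 3-[2-(benzyloxy)-4-methoxy-6-pentylphenoxy]-4-{[(TBS)oxy]methyl}-5-{2-[(TBS)oxy]heptyl}phenol (racemic), via vinylketene 23 (not isolated), via vinylcyclobutenone 24 (not isolated), via dienylketene 25 (not isolated), via cyclohexadienone 26 (not isolated)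
Conditions: PhMe (0.5 M), 110 °C, sealed tube, 13 (1.5 equiv)
Reagents that add atoms: none
Why: Thermal four-electron electrocyclic opening of 22 gives vinylketene 23, whose electrophilic central carbon (future C6) is attacked by the unsubstituted terminus of 13 (future C7) while the oxygen-bearing alkyne carbon (future C8) bonds to the ketene α-carbon (future C8a), a (2+2) cycloaddition that gives 24. Four-electron opening of 24 gives dienylketene 25, and thermally allowed disrotatory six-electron electrocyclisation forms C5–C6 and closes ring A as cyclohexadienone 26, which tautomerises irreversibly to phenol 27. The closest known reaction type is the Danheiser benzannulation of cyclobutenones with alkoxy- and silyloxyacetylenes; an aryl ethynyl ether belongs to the same ynol ether class but is less electron-rich, which is the reason for the higher temperature and the excess of 13. Ring A is closed only by the six-electron electrocyclisation, so no competing mode of ring closure exists. No lasting stereocentre is made: the quaternary carbon of 24 is destroyed on ring opening and the silyloxy-bearing carbon stays racemic. The selectivity needed is the regiochemistry of the (2+2) step, secured by the polarisation of the alkyne by the aryloxy oxygen, which makes the CH terminus the nucleophile and puts the aryloxy group meta to the new hydroxyl and next to C8a. The neutral, aprotic medium should leave both silyl ethers, the benzyl ether and ring B untouched, and ring B, with both ortho positions occupied, cannot compete as a nucleophile.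

Step 12
Reactants: 27 3-[2-(benzyloxy)-4-methoxy-6-pentylphenoxy]-4-{[(TBS)oxy]methyl}-5-{2-[(TBS)oxy]heptyl}phenol
Product: 28 1-(benzyloxy)-3-[2-(benzyloxy)-4-methoxy-6-pentylphenoxy]-4-{[(TBS)oxy]methyl}-5-{2-[(TBS)oxy]heptyl}benzene (racemic)
Conditions: BnBr, K2CO3, DMF, rt
Reagents that add atoms: benzyl bromide, BrCc1ccccc1
Why: Williamson benzylation of an unhindered phenol at room temperature; capping the oxygen para to the benzylic silyl ether removes the path to a quinone methide and protects ring A from the oxidants of step 14.

Step 13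
Reactants: 28 1-(benzyloxy)-3-[2-(benzyloxy)-4-methoxy-6-pentylphenoxy]-4-{[(TBS)oxy]methyl}-5-{2-[(TBS)oxy]heptyl}benzene
Product: 29 {4-(benzyloxy)-2-[2-(benzyloxy)-4-methoxy-6-pentylphenoxy]-6-(2-hydroxyheptyl)phenyl}methanol (racemic)
Conditions: TBAF, THF, 0 °C → rt
Reagents that add atoms: none
Why: Fluoride cleavage of both silyl ethers; acid is avoided because the benzylic C1–O bond, ortho and para to oxygen donors, would ionise and be solvolysed.

Step 14
Reactants: 29 {4-(benzyloxy)-2-[2-(benzyloxy)-4-methoxy-6-pentylphenoxy]-6-(2-hydroxyheptyl)phenyl}methanol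
Product: 31 4-(benzyloxy)-2-[2-(benzyloxy)-4-methoxy-6-pentylphenoxy]-6-(2-oxoheptyl)benzoic acid, via keto aldehyde 30 (not isolated)
Conditions: Dess–Martin periodinane (3 equiv), NaHCO3, CH2Cl2, 0 °C → rt; then NaClO2, NaH2PO4, 2-methylbut-2-ene, t-BuOH/H2O, 0 °C → rt
Reagents that add atoms: sodium chlorite, [Na+].[O-]Cl=O
Why: Dess–Martin oxidation with the oxidant in excess from the start binds both hydroxyls before either carbonyl forms, which disfavours lactol formation, and Pinnick oxidation of crude 30 with a hypochlorite scavenger raises C1 to the acid without chlorinating the electron-rich rings; the racemic carbinol centre is erased here.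

Step 15
Reactants: 31 4-(benzyloxy)-2-[2-(benzyloxy)-4-methoxy-6-pentylphenoxy]-6-(2-oxoheptyl)benzoic acid
Product: 32 6-(benzyloxy)-8-[2-(benzyloxy)-4-methoxy-6-pentylphenoxy]-3-pentyl-1H-isochromen-1-one
Conditions: TsOH·H2O (cat.), PhMe, 80 °C, 4 Å MS
Reagents that add atoms: none
Why: Acid-catalysed enol-lactonisation: the carboxyl group adds to the C3 ketone to give the cyclic hydroxy lactone, and loss of water gives the conjugated six-membered enol lactone, the known fate of 2-(2-oxoalkyl)benzoic acids.

Step 16
Reactants: 32 6-(benzyloxy)-8-[2-(benzyloxy)-4-methoxy-6-pentylphenoxy]-3-pentyl-1H-isochromen-1-one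
Product: 33 6-hydroxy-8-(2-hydroxy-4-methoxy-6-pentylphenoxy)-3-pentyl-1H-isochromen-1-one
Conditions: BCl3, pentamethylbenzene, CH2Cl2, −78 °C; then MeOH
Reagents that add atoms: none
Why: Lewis-acid debenzylation of aryl benzyl ethers with a non-basic cation scavenger; at low temperature it should leave the C3=C4 bond (at risk under hydrogen on a metal), the non-chelated C4' methyl ether, the diaryl ether and the lactone intact, and the scavenger keeps benzyl cations off ring B.

## Compound list

1 | olivetol (5-pentylbenzene-1,3-diol) | CCCCCc1cc(O)cc(O)c1 | starting material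
2 | (2,4-dihydroxy-6-pentylbenzylidene)dimethyliminium chloride | CCCCCc1cc(O)cc(O)c1C=[N+](C)C.[Cl-] | intermediate
3 | 2,4-dihydroxy-6-pentylbenzaldehyde | CCCCCc1cc(O)cc(O)c1C=O | intermediate
4 | 2-hydroxy-4-methoxy-6-pentylbenzaldehyde | CCCCCc1cc(OC)cc(O)c1C=O | intermediate
5 | 2-(benzyloxy)-4-methoxy-6-pentylbenzaldehyde | CCCCCc1cc(OC)cc(OCc2ccccc2)c1C=O | intermediate
6 | 2-(benzyloxy)-4-methoxy-6-pentylphenyl formate | CCCCCc1cc(OC)cc(OCc2ccccc2)c1OC=O | intermediate
7 | 2-(benzyloxy)-4-methoxy-6-pentylphenol | CCCCCc1cc(OC)cc(OCc2ccccc2)c1O | intermediate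
8 | trichloroethylene | ClC=C(Cl)Cl | starting material
9 | dichloroacetylene (dichloroethyne) | ClC#CCl | intermediate
10 | 1-(benzyloxy)-2-{[(E)-1,2-dichloroethenyl]oxy}-5-methoxy-3-pentylbenzene | CCCCCc1cc(OC)cc(OCc2ccccc2)c1O/C(Cl)=C\Cl | intermediate
11 | 1-(benzyloxy)-2-[(chloroethynyl)oxy]-5-methoxy-3-pentylbenzene | CCCCCc1cc(OC)cc(OCc2ccccc2)c1OC#CCl | intermediate
12 | {[2-(benzyloxy)-4-methoxy-6-pentylphenoxy]ethynyl}lithium | CCCCCc1cc(OC)cc(OCc2ccccc2)c1OC#C[Li] | intermediate
13 | 1-(benzyloxy)-2-(ethynyloxy)-5-methoxy-3-pentylbenzene | CCCCCc1cc(OC)cc(OCc2ccccc2)c1OC#C | intermediate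
14 | tert-butyldimethyl(prop-2-yn-1-yloxy)silane | C#CCO[Si](C)(C)C(C)(C)C | starting material
15 | 2-pentyloxirane (1,2-epoxyheptane, racemic) | CCCCCC1CO1 | starting material
16 | {3-[(TBS)oxy]prop-1-yn-1-yl}lithium | [Li]C#CCO[Si](C)(C)C(C)(C)C | intermediate
17 | 1-[(TBS)oxy]dec-2-yn-5-ol (racemic) | CCCCCC(O)CC#CCO[Si](C)(C)C(C)(C)C | intermediate
18 | 1,5-bis[(TBS)oxy]dec-2-yne (racemic) | CCCCCC(CC#CCO[Si](C)(C)C(C)(C)C)O[Si](C)(C)C(C)(C)C | intermediate
19 | trichloroacetyl chloride | ClC(Cl)(Cl)C(Cl)=O | starting material
20 | dichloroketene (2,2-dichloroethen-1-one) | ClC(Cl)=C=O | intermediate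
21 | 4,4-dichloro-2-{[(TBS)oxy]methyl}-3-{2-[(TBS)oxy]heptyl}cyclobut-2-en-1-one (racemic) | CCCCCC(CC1=C(CO[Si](C)(C)C(C)(C)C)C(=O)C1(Cl)Cl)O[Si](C)(C)C(C)(C)C | intermediate
22 | 2-{[(TBS)oxy]methyl}-3-{2-[(TBS)oxy]heptyl}cyclobut-2-en-1-one (racemic) | CCCCCC(CC1=C(CO[Si](C)(C)C(C)(C)C)C(=O)C1)O[Si](C)(C)C(C)(C)C | intermediate
23 | 2-{[(TBS)oxy]methyl}-3-{2-[(TBS)oxy]heptyl}buta-1,3-dien-1-one (racemic) | CCCCCC(CC(=C)C(CO[Si](C)(C)C(C)(C)C)=C=O)O[Si](C)(C)C(C)(C)C | intermediate
24 | 3-[2-(benzyloxy)-4-methoxy-6-pentylphenoxy]-4-{[(TBS)oxy]methyl}-4-{4-[(TBS)oxy]non-1-en-2-yl}cyclobut-2-en-1-one (diastereomer mixture) | CCCCCC(CC(=C)C1(CO[Si](C)(C)C(C)(C)C)C(=O)C=C1Oc1c(OCc2ccccc2)cc(OC)cc1CCCCC)O[Si](C)(C)C(C)(C)C | intermediate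
25 | 3-[2-(benzyloxy)-4-methoxy-6-pentylphenoxy]-4-{[(TBS)oxy]methyl}-5-{2-[(TBS)oxy]heptyl}hexa-1,3,5-trien-1-one (racemic, alkene geometry not fixed) | CCCCCC(CC(=C)C(CO[Si](C)(C)C(C)(C)C)=C(C=C=O)Oc1c(OCc2ccccc2)cc(OC)cc1CCCCC)O[Si](C)(C)C(C)(C)C | intermediate
26 | 3-[2-(benzyloxy)-4-methoxy-6-pentylphenoxy]-4-{[(TBS)oxy]methyl}-5-{2-[(TBS)oxy]heptyl}cyclohexa-2,4-dien-1-one (racemic) | CCCCCC(CC1=C(CO[Si](C)(C)C(C)(C)C)C(Oc2c(OCc3ccccc3)cc(OC)cc2CCCCC)=CC(=O)C1)O[Si](C)(C)C(C)(C)C | intermediate
27 | 3-[2-(benzyloxy)-4-methoxy-6-pentylphenoxy]-4-{[(TBS)oxy]methyl}-5-{2-[(TBS)oxy]heptyl}phenol (racemic) | CCCCCC(Cc1cc(O)cc(Oc2c(OCc3ccccc3)cc(OC)cc2CCCCC)c1CO[Si](C)(C)C(C)(C)C)O[Si](C)(C)C(C)(C)C | intermediate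
28 | 1-(benzyloxy)-3-[2-(benzyloxy)-4-methoxy-6-pentylphenoxy]-4-{[(TBS)oxy]methyl}-5-{2-[(TBS)oxy]heptyl}benzene (racemic) | CCCCCC(Cc1cc(OCc2ccccc2)cc(Oc2c(OCc3ccccc3)cc(OC)cc2CCCCC)c1CO[Si](C)(C)C(C)(C)C)O[Si](C)(C)C(C)(C)C | intermediate
29 | {4-(benzyloxy)-2-[2-(benzyloxy)-4-methoxy-6-pentylphenoxy]-6-(2-hydroxyheptyl)phenyl}methanol (racemic) | CCCCCC(O)Cc1cc(OCc2ccccc2)cc(Oc2c(OCc3ccccc3)cc(OC)cc2CCCCC)c1CO | intermediate
30 | 4-(benzyloxy)-2-[2-(benzyloxy)-4-methoxy-6-pentylphenoxy]-6-(2-oxoheptyl)benzaldehyde | CCCCCC(=O)Cc1cc(OCc2ccccc2)cc(Oc2c(OCc3ccccc3)cc(OC)cc2CCCCC)c1C=O | intermediate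
31 | 4-(benzyloxy)-2-[2-(benzyloxy)-4-methoxy-6-pentylphenoxy]-6-(2-oxoheptyl)benzoic acid | CCCCCC(=O)Cc1cc(OCc2ccccc2)cc(Oc2c(OCc3ccccc3)cc(OC)cc2CCCCC)c1C(=O)O | intermediate
32 | 6-(benzyloxy)-8-[2-(benzyloxy)-4-methoxy-6-pentylphenoxy]-3-pentyl-1H-isochromen-1-one | CCCCCc1cc2cc(OCc3ccccc3)cc(Oc3c(OCc4ccccc4)cc(OC)cc3CCCCC)c2c(=O)o1 | intermediate
33 | 6-hydroxy-8-(2-hydroxy-4-methoxy-6-pentylphenoxy)-3-pentyl-1H-isochromen-1-one | CCCCCc1cc2cc(O)cc(Oc3c(O)cc(OC)cc3CCCCC)c2c(=O)o1 | target

## Step count and least certain steps

Total step count: 16. Longest linear sequence: 12 steps (steps 1 to 6, then 11 to 16). The second branch (steps 7 to 10) joins at step 11.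

Step 11 (key step). The most likely failure is slow capture of vinylketene 23 by the alkyne, because an aryloxy group donates less than an alkoxy or silyloxy group. Ketene self-condensation, acylation of the product phenol by 23 and thermal oligomerisation of 13 would then compete. Prolonged heating could also ionise the benzylic silyl ether para to the new hydroxyl. The fallback sets out from 7 and returns at 32, and makes the ether by nucleophilic aromatic substitution with the hindered partner as the nucleophile.
- Commercial 2-bromo-4,6-difluorobenzaldehyde is treated with benzyl alcohol and NaH in THF at 0 °C; the para fluoride is displaced to give 4-(benzyloxy)-2-bromo-6-fluorobenzaldehyde F1.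
- The phenoxide of 7 (K2CO3, DMF, 100 °C) displaces the fluoride activated by the ortho formyl group to give 4-(benzyloxy)-2-[2-(benzyloxy)-4-methoxy-6-pentylphenoxy]-6-bromobenzaldehyde F2.
- Sonogashira coupling with hept-1-yne (Pd(PPh3)2Cl2, CuI, Et3N) gives 4-(benzyloxy)-2-[2-(benzyloxy)-4-methoxy-6-pentylphenoxy]-6-(hept-1-yn-1-yl)benzaldehyde F3.
- Pinnick oxidation gives 4-(benzyloxy)-2-[2-(benzyloxy)-4-methoxy-6-pentylphenoxy]-6-(hept-1-yn-1-yl)benzoic acid F4.
- 6-endo cycloisomerisation of the alkynyl acid with catalytic AgOTf gives 32.

Step 9. The most likely failure is incomplete regiocontrol in the ketene–alkyne addition, since the two alkyne substituents differ only in how far the oxygen is from the triple bond. Chlorine migration in 21 and loss of silyl groups to ZnCl2 are lesser risks. The fallback sets out from 15 and returns at 22, and fixes the regiochemistry with an ynol ether.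
- Lithiated ethoxyacetylene (commercial) is hydroxymethylated with paraformaldehyde to 3-ethoxyprop-2-yn-1-ol F5 and silylated to tert-butyl[(3-ethoxyprop-2-yn-1-yl)oxy]dimethylsilane F6.
- 20 adds to F6 with the oxygen-bearing carbon bonded to CCl2, giving 4,4-dichloro-3-ethoxy-2-{[(TBS)oxy]methyl}cyclobut-2-en-1-one F7.
- Zinc, AcOH and TMEDA give 3-ethoxy-2-{[(TBS)oxy]methyl}cyclobut-2-en-1-one F8.
- Reductive lithiation of 15 with lithium 4,4'-di-tert-butylbiphenylide in THF at −78 °C gives lithium 1-lithioheptan-2-olate F9, which adds to the carbonyl group of F8.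
- Mild aqueous acid hydrolyses the enol ether with carbonyl transposition to 3-(2-hydroxyheptyl)-2-{[(TBS)oxy]methyl}cyclobut-2-en-1-one F10.
- Silylation (TBSCl, imidazole) gives 22.

Step 6. The most likely failure is loss of the terminal aryl ynol ether during isolation, by hydration on silica or oligomerisation on concentration; metalation by excess n-BuLi is a lesser risk. The fallback sets out from 12 and returns at 13, and uses a storable silyl-capped form. The acetylide 12 is quenched with chlorotriisopropylsilane to give {[2-(benzyloxy)-4-methoxy-6-pentylphenoxy]ethynyl}tri(propan-2-yl)silane F11, which can be chromatographed and stored. TBAF in THF at 0 °C removes the silyl group just before use, and the extract of 13 is exchanged into toluene and taken straight into step 11.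

Step 14. The most likely failure is lactol capture. If the benzylic alcohol is oxidised before the secondary one, the hydroxy aldehyde closes to a lactol and is oxidised to the 3,4-dihydroisocoumarin, which has the wrong oxidation level at C3. Aldol condensation of 30 onto its own aldehyde is a second risk. The fallback sets out from 29 and returns at 31, and oxidises the two carbons in sequence.
- Selective silylation of the primary hydroxyl (TBSCl 1.05 equiv, imidazole, CH2Cl2, 0 °C) gives 1-{5-(benzyloxy)-3-[2-(benzyloxy)-4-methoxy-6-pentylphenoxy]-2-{[(TBS)oxy]methyl}phenyl}heptan-2-ol F12.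
- Dess–Martin oxidation gives 1-{5-(benzyloxy)-3-[2-(benzyloxy)-4-methoxy-6-pentylphenoxy]-2-{[(TBS)oxy]methyl}phenyl}heptan-2-one F13.
- TBAF gives 1-{5-(benzyloxy)-3-[2-(benzyloxy)-4-methoxy-6-pentylphenoxy]-2-(hydroxymethyl)phenyl}heptan-2-one F14.
- Dess–Martin and then Pinnick oxidation, with no free hydroxyl left to trap the aldehyde, give 31.

## Further compounds

F1 | step 11 | 4-(benzyloxy)-2-bromo-6-fluorobenzaldehyde | O=Cc1c(F)cc(OCc2ccccc2)cc1Br
F2 | step 11 | 4-(benzyloxy)-2-[2-(benzyloxy)-4-methoxy-6-pentylphenoxy]-6-bromobenzaldehyde | CCCCCc1cc(OC)cc(OCc2ccccc2)c1Oc1cc(OCc2ccccc2)cc(Br)c1C=O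
F3 | step 11 | 4-(benzyloxy)-2-[2-(benzyloxy)-4-methoxy-6-pentylphenoxy]-6-(hept-1-yn-1-yl)benzaldehyde | CCCCCC#Cc1cc(OCc2ccccc2)cc(Oc2c(OCc3ccccc3)cc(OC)cc2CCCCC)c1C=O
F4 | step 11 | 4-(benzyloxy)-2-[2-(benzyloxy)-4-methoxy-6-pentylphenoxy]-6-(hept-1-yn-1-yl)benzoic acid | CCCCCC#Cc1cc(OCc2ccccc2)cc(Oc2c(OCc3ccccc3)cc(OC)cc2CCCCC)c1C(=O)O
F5 | step 9 | 3-ethoxyprop-2-yn-1-ol | CCOC#CCO
F6 | step 9 | tert-butyl[(3-ethoxyprop-2-yn-1-yl)oxy]dimethylsilane | CCOC#CCO[Si](C)(C)C(C)(C)C
F7 | step 9 | 4,4-dichloro-3-ethoxy-2-{[(TBS)oxy]methyl}cyclobut-2-en-1-one | CCOC1=C(CO[Si](C)(C)C(C)(C)C)C(=O)C1(Cl)Cl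
F8 | step 9 | 3-ethoxy-2-{[(TBS)oxy]methyl}cyclobut-2-en-1-one | CCOC1=C(CO[Si](C)(C)C(C)(C)C)C(=O)C1
F9 | step 9 | lithium 1-lithioheptan-2-olate (racemic) | [Li]CC(O[Li])CCCCC
F10 | step 9 | 3-(2-hydroxyheptyl)-2-{[(TBS)oxy]methyl}cyclobut-2-en-1-one (racemic) | CCCCCC(O)CC1=C(CO[Si](C)(C)C(C)(C)C)C(=O)C1
F11 | step 6 | {[2-(benzyloxy)-4-methoxy-6-pentylphenoxy]ethynyl}tri(propan-2-yl)silane | CCCCCc1cc(OC)cc(OCc2ccccc2)c1OC#C[Si](C(C)C)(C(C)C)C(C)C
F12 | step 14 | 1-{5-(benzyloxy)-3-[2-(benzyloxy)-4-methoxy-6-pentylphenoxy]-2-{[(TBS)oxy]methyl}phenyl}heptan-2-ol (racemic) | CCCCCC(O)Cc1cc(OCc2ccccc2)cc(Oc2c(OCc3ccccc3)cc(OC)cc2CCCCC)c1CO[Si](C)(C)C(C)(C)C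
F13 | step 14 | 1-{5-(benzyloxy)-3-[2-(benzyloxy)-4-methoxy-6-pentylphenoxy]-2-{[(TBS)oxy]methyl}phenyl}heptan-2-one | CCCCCC(=O)Cc1cc(OCc2ccccc2)cc(Oc2c(OCc3ccccc3)cc(OC)cc2CCCCC)c1CO[Si](C)(C)C(C)(C)C
F14 | step 14 | 1-{5-(benzyloxy)-3-[2-(benzyloxy)-4-methoxy-6-pentylphenoxy]-2-(hydroxymethyl)phenyl}heptan-2-one | CCCCCC(=O)Cc1cc(OCc2ccccc2)cc(Oc2c(OCc3ccccc3)cc(OC)cc2CCCCC)c1CO
A1 | alternative 1 | 5-(benzyloxy)-3-[2-(benzyloxy)-4-methoxy-6-pentylphenoxy]-2-(trimethylsilyl)phenyl trifluoromethanesulfonate | CCCCCc1cc(OC)cc(OCc2ccccc2)c1Oc1cc(OCc2ccccc2)cc(OS(=O)(=O)C(F)(F)F)c1[Si](C)(C)C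
A2 | alternative 1 | dimethyl malonate | COC(=O)CC(=O)OC
A3 | alternative 1 | methyl 4-(benzyloxy)-2-[2-(benzyloxy)-4-methoxy-6-pentylphenoxy]-6-(2-methoxy-2-oxoethyl)benzoate | CCCCCc1cc(OC)cc(OCc2ccccc2)c1Oc1cc(OCc2ccccc2)cc(CC(=O)OC)c1C(=O)OC
A4 | alternative 2 | 2,2-dimethyl-6-[2,4-dioxo-5-(2-pentyl-1,3-dioxolan-2-yl)pentyl]-4H-1,3-dioxin-4-one | CCCCCC1(CC(=O)CC(=O)CC2=CC(=O)OC(C)(C)O2)OCCO1
A5 | alternative 2 | 6,8-dihydroxy-3-pentyl-1H-isochromen-1-one | CCCCCc1cc2cc(O)cc(O)c2c(=O)o1
A6 | alternative 3 | dimethyl 2-[5-(benzyloxy)-2-(methoxycarbonyl)-3-methylphenoxy]malonate | COC(=O)C(Oc1cc(OCc2ccccc2)cc(C)c1C(=O)OC)C(=O)OC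
A7 | alternative 3 | (E)-non-3-en-2-one | CCCCC/C=C/C(C)=O
A8 | alternative 3 | methyl 1-[5-(benzyloxy)-2-(methoxycarbonyl)-3-methylphenoxy]-2,4-dioxo-6-pentylcyclohexane-1-carboxylate (diastereomer mixture) | CCCCCC1CC(=O)CC(=O)C1(Oc1cc(OCc2ccccc2)cc(C)c1C(=O)OC)C(=O)OC
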